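## Analysis of the target

Capillaridin A (15) is a single furan ring in which every position is substituted. C2 carries a phenyl group, C3 a 3-oxobut-1-ynyl arm, C4 a methyl group and C5 a 3-oxo-3-phenylprop-1-ynyl arm. There is no stereocentre, so the problem is one of regiochemistry on the ring and of the timing of the functional groups. Both arms are ynones and therefore strong Michael acceptors, the C3 arm is also an enolisable methyl ketone, and the 2-alkynylfuran core is electron-rich and sensitive to strong acid and to oxidants. The difficulty is twofold: four different groups must be placed on four contiguous ring atoms without ambiguity, and two similar but non-identical alkynyl ketone arms on C3 and C5 must be told apart and unveiled late. The strategy rests on the segment O1–C5–C4, which with its alkynyl group on C5 and its methyl group on C4 is the skeleton of an α-hydroxy methyl ketone with a propargylic carbinol carbon (5). C2 with its phenyl group and C3 are the two sp carbons of ynone 6. Joining the two leaves an acetyl group on C3, which holds exactly the two carbons of the C3 alkyne, and delivers the C5 alkyne as an inert silyl-capped unit, so that C5 never passes through a carbonyl oxidation state.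

## Retrosynthetic reasoning

The last bond to be made is the C(sp)–C(O) bond of the benzoyl ynone on C5, cut to the terminal alkyne 13 and benzoyl chloride 14. This arm goes first in the backward direction because the aryl ynone is the most electrophilic group of 15 and would not survive an organometallic or strongly basic step. A palladium/copper-catalysed acyl Sonogashira coupling forms it under a tertiary amine at room temperature, which the methyl ynone already present on C3 should tolerate.

Alkyne 13 is traced to its silyl-capped form 12. No skeletal bond is cut. The triisopropylsilyl group keeps the C5 alkyne silent through everything that precedes, and the forward step must remove it with buffered fluoride without letting a basic species add to the ynone.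

In 12 the C(sp)–C(O) bond of the C3 arm is cut, to lithium acetylide 11 and Weinreb amide 9. Cutting here, and not at the ring–alkyne bond, avoids a cross-coupling at the hindered C3 position between phenyl and methyl, and the chelated adduct of 11 and 9 stops at the ketone stage. Because the C5 alkyne is still capped, no second acetylide can form.

The metalated ethynyl group of 11 is read as a dehydrated acetyl group, so 11 is traced through enol phosphate 10 to methyl ketone 8. This is a change of functional group and not a disconnection. It is what makes the plan work, because the acetyl group is also the activating group that the ring-forming step needs. The elimination delivers the alkyne directly as its lithium salt, so the acylation can follow in the same flask and the carbon nucleophile does not have to be generated a second time. The forward reaction has to enolise only the acetyl methyl, which is the sole enolisable position of 8.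

Furan 8 is cut at O1–C2 and C3–C4, to acyloin 5 and ynone 6, with hydroxydihydrofuran 7 between them. These cuts divide the ring into a two-carbon unit (C2–C3) that is electrophilic at C2 and becomes nucleophilic at C3, and a three-atom unit (O1–C5–C4) of matching polarity. Each piece brings two of the four substituents, so the substitution pattern follows from connectivity. Any cut that made C5 a carbonyl carbon would force the C5 alkyne to be introduced later. The forward reaction must join the hydroxyl oxygen of 5 to the phenyl-bearing carbon of 6, close C3–C4 by aldol addition, and dehydrate 7.

Acyloin 5 is cut between its carbinol carbon and its carbonyl carbon, to ynal 2 and the acetyl anion equivalent 1-ethoxyvinyllithium 3, made from ethyl vinyl ether 1. The adduct 4 is the enol ether of 5. Two commercial compounds and one flask give the hydroxy ketone at the right oxidation level.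

## Alternatives that were turned down

Alternative 1: The ring is cut at O1–C2 together with the bond from C3 to the first sp carbon of its arm. The precursor is the yne-diol A2, 3-methyl-1-phenyl-6-(trimethylsilyl)hexa-1,5-diyne-3,4-diol.
- Forward key step: AuCl activates the phenyl-substituted alkyne of A2 and the secondary hydroxyl adds to the phenyl-bearing carbon in a 5-endo-dig closure. The tertiary carbinol is dehydrated, and the C3–gold bond is captured by the alkynyl benziodoxolone A3, 1-[(triisopropylsilyl)ethynyl]-1,2-benziodoxol-3(1H)-one. The product is the bis(silylalkynyl)furan A1.
- For it: the regiochemistry is locked by the positions of the two hydroxyls, and gold-catalysed cycloisomerisation of such diols is dependable. On one point it is stronger than the chosen route: both arms sit on the ring as differentiated silyl alkynes straight after ring formation, so no ketone has to be turned into an alkyne with strong base.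
- Against it: the alkynylation must outrun protodeauration, yet every turnover of the cyclisation releases a proton from the attacking hydroxyl and a molecule of water next to the vinyl–gold bond. The expected default is protodeauration, which leaves C3 unsubstituted, a position flanked by phenyl and methyl and poorly disposed to later alkynylation. A3 also has to take monovalent gold to trivalent gold in the presence of a free diol.
- Downstream: both silyl groups of A1 must be removed in turn and each alkyne acylated, so the second acylation again has to be run next to a finished ynone.
- Comparison: the route would be no shorter, since four steps follow the key step against three in the chosen route. The chosen route offers a metal-free ring construction made only of elementary steps with direct precedent.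

Alternative 2: The C3=C4 double bond is cut through the butenolide A4, 3-methyl-5-phenyl-4-[(triisopropylsilyl)ethynyl]furan-2(5H)-one. Its lactone carbonyl carbon is the future C5, its methyl-bearing carbon C4, its alkynyl-bearing carbon C3 and its phenyl-bearing sp3 carbon C2. The precursor is the phosphonate ester A5, 2-oxo-1-phenyl-4-(triisopropylsilyl)but-3-yn-1-yl 2-(diethoxyphosphoryl)propanoate.
- Forward key step: LiCl and an amidine base deprotonate the phosphonate of A5, and the carbanion closes onto the ynone carbonyl in an intramolecular Horner–Wadsworth–Emmons reaction.
- For it: the closure is reliable and every substituent position is dictated by the ester tether. As a single ring-forming event it is at least as predictable as the chosen annulation, and it never passes through an allenolate.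
- Against it: A4 is not a furan. Its lactone carbonyl must be enolised, O-sulfonylated and cross-coupled before C5 carries an alkyne, so C5 is built at the carboxyl level only to be taken down again. A5 contains a C–H that is benzylic, α to the ynone carbonyl and α to the acyloxy group. It competes with the phosphonate C–H for the base and opens enolisation and acyl migration. A5 itself needs several steps.
- Comparison: the route would be three to four steps longer. The chosen route gives the aromatic ring directly with the C5 alkyne already in place.

Alternative 3: The ring is cut at O1–C5 and C4=C5. The precursors are the enone A7, 5-[(tert-butyldimethylsilyl)oxy]-2-ethylidene-1-phenylhex-3-yn-1-one, and the acid chloride A8, 3-(triisopropylsilyl)prop-2-ynoyl chloride.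
- Forward key step: a trialkylphosphine adds to the β-carbon of A7 (the future C4), the enolate oxygen is acylated by A8, and a tertiary amine generates the ylide. The ylide closes onto the new ester carbonyl in an intramolecular Wittig reaction to give the furan A6 and a phosphine oxide.
- For it: the fully substituted furan forms in one flask. The C3 arm arrives with all four carbons and its oxygen as a protected propargylic alcohol, so only deprotection and oxidation remain for that arm. This is stronger than the chosen route, which builds that arm from an acetyl group in one strongly basic operation.
- Against it: A7 is a cross-conjugated 2-alkynyl enone that needs its own multistep synthesis. Its β-carbon bears a methyl group and its α-carbon is branched, which slows the phosphine addition, and the distal alkyne carbon is a second acceptor site. A8 is itself an excellent acceptor for the phosphine, so the two reagents can consume each other. Phosphine oxide is formed stoichiometrically.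
- Comparison: after the key step four steps remain (two deprotections, an oxidation and an acylation) against three in the chosen route. Before it, three or more steps stand against one.

Key step: step 2

Remark on the chemistry: the carbinol centres of 4, 5 and 7 are formed without control, which is immaterial because every sp3 centre is erased when 7 aromatises to 8.

## Route

Step 1
Reactants: 1 ethyl vinyl ether; 2 3-(triisopropylsilyl)prop-2-ynal
Product: 5 3-hydroxy-5-(triisopropylsilyl)pent-4-yn-2-one (racemic), via 1-ethoxyvinyllithium 3 (not isolated), via enol ether carbinol 4 (not isolated)
Conditions: 1 (2.0 equiv), t-BuLi (1.5 equiv), THF, −78 → 0 °C; 2, −78 °C; then 0.5 M HCl, THF, 0 °C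
Reagents that add atoms: water, O
Why: Metalated ethyl vinyl ether 3 is a hard acetyl anion equivalent that adds 1,2 to the aldehyde of 2 (organolithium addition to an ynal); dilute acid then protonates the enol ether terminus of 4, water captures the oxocarbenium ion and ethanol is lost, which reveals the methyl ketone without touching the silyl alkyne. The carbinol centre is formed racemic and later becomes the sp2 carbon C5.

Step 2
Reactants: 5 3-hydroxy-5-(triisopropylsilyl)pent-4-yn-2-one (racemic); 6 4-phenylbut-3-yn-2-one
Product: 8 1-{4-methyl-2-phenyl-5-[(triisopropylsilyl)ethynyl]furan-3-yl}ethan-1-one, via hydroxydihydrofuran 7 (not isolated)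
Conditions: Cs2CO3 (20 mol %), 6 (1.2 equiv), MeCN, −20 → 0 °C, slow addition of 5; then p-TsOH·H2O (60 mol %), rt
Reagents that add atoms: none
Why: The carbonate generates a small stationary concentration of the alkoxide of 5, which adds to the phenyl-bearing β-carbon of ynone 6 (O1–C2) and gives an allenolate. The α-carbon of this allenolate attacks the methyl ketone of the same molecule (C3–C4) in a 5-exo-trig aldol closure, the only ring formed, and the resulting tertiary alkoxide of 7 passes its charge to the next molecule of 5, so the base is needed only in catalytic amount. Acid then ionises the tertiary C4 carbinol, whose cation is stabilised through the C2=C3 enol ether by O1, and loss of the propargylic C5–H gives the aromatic furan; elimination toward the methyl group would converge on the same furan by tautomerisation. The closest known reaction type is the base-mediated oxa-Michael–aldol condensation of α-hydroxy ketones with activated alkynes to furans. The two stereocentres of 7 (C4 and C5) are formed without control and are both destroyed on dehydration, so no controlling element is needed. The step needs O- rather than C-attack of the acyloin and β- rather than carbonyl attack on 6; the polarity of the ynone fixes the regiochemistry, with oxygen on C2 and the acetyl group on C3. The weak heterogeneous base, the low temperature and the slow addition of 5 to an excess of 6 keep the acyloin anion short-lived, which limits enolisation at its doubly activated C–H. The aprotic medium with little free hydroxyl lets the allenolate cyclise before it is protonated.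

Step 3
Reactants: 8 1-{4-methyl-2-phenyl-5-[(triisopropylsilyl)ethynyl]furan-3-yl}ethan-1-one; 9 N-methoxy-N-methylacetamide
Product: 12 4-{4-methyl-2-phenyl-5-[(triisopropylsilyl)ethynyl]furan-3-yl}but-3-yn-2-one, via enol phosphate 10 (not isolated), via lithium acetylide 11 (not isolated)
Conditions: LiN(iPr)2 (1.1 equiv), THF, −78 °C; ClP(O)(OEt)2 (1.1 equiv), −78 °C → rt; cannulation into LiN(iPr)2 (2.2 equiv), THF, −78 °C → rt; then 9 (2.0 equiv), −78 → 0 °C; inverse quench into cold 1 M HCl
Reagents that add atoms: none
Why: This is Negishi's conversion of a methyl ketone into an alkyne, stopped at the acetylide and trapped in the same flask: kinetic enolisation of the only enolisable position and O-phosphorylation by diethyl chlorophosphate give 10, and two further equivalents of amide base bring about β-elimination of diethyl phosphate and deprotonation of the new alkyne to 11, while the ring has no C–H and the silyl alkyne is inert to amide base. Acetylide 11 then acylates Weinreb amide 9 (Weinreb ketone synthesis); the chelated tetrahedral adduct cannot collapse before work-up, so no second addition occurs, and the excess of 9 absorbs the small surplus of amide base. The acidic inverse quench protonates diisopropylamine and the released N,O-dimethylhydroxylamine before either can add to the new ynone.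

Step 4
Reactants: 12 4-{4-methyl-2-phenyl-5-[(triisopropylsilyl)ethynyl]furan-3-yl}but-3-yn-2-one
Product: 13 4-(5-ethynyl-4-methyl-2-phenylfuran-3-yl)but-3-yn-2-one
Conditions: TBAF (1.5 equiv), AcOH (1.5 equiv), THF, 0 °C → rt
Reagents that add atoms: none
Why: Fluoride-induced protodesilylation of a silyl alkyne: fluoride attacks silicon and the departing sp carbanion is protonated at once by acetic acid. The buffer keeps hydroxide and alkoxide out of the medium, so the methyl ynone should be neither attacked at its β-carbon nor enolised; 13 is used directly in step 5.

Step 5
Reactants: 13 4-(5-ethynyl-4-methyl-2-phenylfuran-3-yl)but-3-yn-2-one; 14 benzoyl chloride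
Product: 15 Capillaridin A = 4-[4-methyl-5-(3-oxo-3-phenylprop-1-yn-1-yl)-2-phenylfuran-3-yl]but-3-yn-2-one
Conditions: PdCl2(PPh3)2 (2 mol %), CuI (4 mol %), Et3N (1.5 equiv), 14 (1.2 equiv), THF, rt, Ar
Reagents that add atoms: none
Why: Acyl Sonogashira coupling: zerovalent palladium formed in situ inserts into the C–Cl bond of 14, the copper acetylide made from 13 with CuI and Et3N transmetalates to the acyl complex of divalent palladium, and reductive elimination forms the C(sp)–C(O) bond. The tertiary amine cannot add irreversibly to either ynone, 14 has no α-hydrogen, and exclusion of air suppresses alkyne homocoupling.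

## Compound list

1 | ethyl vinyl ether | C=COCC | starting material
2 | 3-(triisopropylsilyl)prop-2-ynal | O=CC#C[Si](C(C)C)(C(C)C)C(C)C | starting material
3 | 1-ethoxyvinyllithium | [Li]C(=C)OCC | intermediate
4 | 2-ethoxy-5-(triisopropylsilyl)pent-1-en-4-yn-3-ol (racemic) | C=C(OCC)C(O)C#C[Si](C(C)C)(C(C)C)C(C)C | intermediate
5 | 3-hydroxy-5-(triisopropylsilyl)pent-4-yn-2-one (racemic) | CC(=O)C(O)C#C[Si](C(C)C)(C(C)C)C(C)C | intermediate
6 | 4-phenylbut-3-yn-2-one | CC(=O)C#Cc1ccccc1 | starting material
7 | 1-{4-hydroxy-4-methyl-2-phenyl-5-[(triisopropylsilyl)ethynyl]-4,5-dihydrofuran-3-yl}ethan-1-one (mixture of racemic diastereomers) | CC(=O)C1=C(c2ccccc2)OC(C#C[Si](C(C)C)(C(C)C)C(C)C)C1(C)O | intermediate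
8 | 1-{4-methyl-2-phenyl-5-[(triisopropylsilyl)ethynyl]furan-3-yl}ethan-1-one | CC(=O)c1c(-c2ccccc2)oc(C#C[Si](C(C)C)(C(C)C)C(C)C)c1C | intermediate
9 | N-methoxy-N-methylacetamide | CON(C)C(C)=O | starting material
10 | 1-{4-methyl-2-phenyl-5-[(triisopropylsilyl)ethynyl]furan-3-yl}ethenyl diethyl phosphate | C=C(OP(=O)(OCC)OCC)c1c(-c2ccccc2)oc(C#C[Si](C(C)C)(C(C)C)C(C)C)c1C | intermediate
11 | lithium {4-methyl-2-phenyl-5-[(triisopropylsilyl)ethynyl]furan-3-yl}ethynide | [Li]C#Cc1c(-c2ccccc2)oc(C#C[Si](C(C)C)(C(C)C)C(C)C)c1C | intermediate
12 | 4-{4-methyl-2-phenyl-5-[(triisopropylsilyl)ethynyl]furan-3-yl}but-3-yn-2-one | CC(=O)C#Cc1c(-c2ccccc2)oc(C#C[Si](C(C)C)(C(C)C)C(C)C)c1C | intermediate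
13 | 4-(5-ethynyl-4-methyl-2-phenylfuran-3-yl)but-3-yn-2-one | CC(=O)C#Cc1c(-c2ccccc2)oc(C#C)c1C | intermediate
14 | benzoyl chloride | O=C(Cl)c1ccccc1 | starting material
15 | Capillaridin A, 4-[4-methyl-5-(3-oxo-3-phenylprop-1-yn-1-yl)-2-phenylfuran-3-yl]but-3-yn-2-one | CC(=O)C#Cc1c(-c2ccccc2)oc(C#CC(=O)c2ccccc2)c1C | target

## Step count and least certain steps

Total step count: 5. Longest linear sequence: 5 steps, from 1 and 2 to 15; 6, 9 and 14 are commercial and enter directly.

Step 2 (key step). The most likely failure is base-induced enolisation of 5 at its C–H, which is α to the ketone, α to oxygen and propargylic. This would move the carbonyl into conjugation with the alkyne, or lead to C-alkylation, before the hydroxyl has added to 6. A second failure is protonation of the allenolate before the aldol closure, which would leave the sequence stalled at the open-chain oxa-Michael stage. The fallback removes the sensitive propargylic acyloin and installs the C5 alkyne by cross-coupling. It sets out from 6 and returns at 8. Hydroxyacetone, which has no propargylic C–H, would be condensed with 6 under the same carbonate and acid sequence; this should pass through 1-(4-hydroxy-4-methyl-2-phenyl-4,5-dihydrofuran-3-yl)ethan-1-one F1 and give 1-(4-methyl-2-phenylfuran-3-yl)ethan-1-one F2. Bromination with NBS in DMF at 0 °C at the only free ring position would give 1-(5-bromo-4-methyl-2-phenylfuran-3-yl)ethan-1-one F3. Sonogashira coupling of F3 with ethynyltri(propan-2-yl)silane (PdCl2(PPh3)2, CuI, Et3N) would then give 8.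

Step 3. The most likely failure is attack of the amide base at phosphorus, or 1,3-migration of the phosphoryl group in the metalated vinyl phosphate, in place of β-elimination. Incomplete O-phosphorylation of the enolate, which is crowded by phenyl and methyl, is a second risk. A third is consumption of 9 by surplus amide base, or amine addition to the new ynone during the quench, because the acetylide is acylated in the flask in which it is formed. The fallback replaces ketone dehydration by one-carbon homologation of an aldehyde and acylates an isolated, purified alkyne. It sets out from 5 and returns at 12. Compound 5 would be annulated as in step 2 with methyl 3-phenylprop-2-ynoate in place of 6; this should pass through methyl 4-hydroxy-4-methyl-2-phenyl-5-[(triisopropylsilyl)ethynyl]-4,5-dihydrofuran-3-carboxylate F4 and give methyl 4-methyl-2-phenyl-5-[(triisopropylsilyl)ethynyl]furan-3-carboxylate F5. Reduction with iBu2AlH (2.5 equiv, CH2Cl2, −78 → 0 °C) would give {4-methyl-2-phenyl-5-[(triisopropylsilyl)ethynyl]furan-3-yl}methanol F6, and oxidation with activated MnO2 in CH2Cl2 would give 4-methyl-2-phenyl-5-[(triisopropylsilyl)ethynyl]furan-3-carbaldehyde F7. Homologation of F7 with dimethyl (1-diazo-2-oxopropyl)phosphonate and K2CO3 in MeOH (Ohira–Bestmann variant of the Seyferth–Gilbert reaction) would give 3-ethynyl-4-methyl-2-phenyl-5-[(triisopropylsilyl)ethynyl]furan F8; the triisopropylsilyl alkyne should survive these conditions. Deprotonation of F8 with n-BuLi (1.05 equiv, THF, −78 °C) would give 11 free of amine and phosphate salts, and acylation with 9 followed by the inverse acidic quench would give 12.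

Step 4. The most likely failure is loss of material by conjugate addition of basic species to the methyl ynone, or by enolisation and condensation of its methyl ketone, while the hindered Si–C(sp) bond is cleaved only slowly under buffering. The fallback keeps both arms at the alcohol oxidation level until the end. It sets out from 8 and returns at 15. Ketone 8 would be carried through enol phosphate 10 to lithium acetylide 11 as in step 3, and 11 would be trapped with acetaldehyde in place of 9 to give 4-{4-methyl-2-phenyl-5-[(triisopropylsilyl)ethynyl]furan-3-yl}but-3-yn-2-ol F9 (racemic). Unbuffered TBAF in THF, acceptable here because no ynone is present, would give 4-(5-ethynyl-4-methyl-2-phenylfuran-3-yl)but-3-yn-2-ol F10 (racemic). Double deprotonation with n-BuLi (2.2 equiv) and addition to benzaldehyde would give 4-[5-(3-hydroxy-3-phenylprop-1-yn-1-yl)-4-methyl-2-phenylfuran-3-yl]but-3-yn-2-ol F11 (mixture of diastereomers). Oxidation of both propargylic alcohols with Dess–Martin periodinane (NaHCO3, CH2Cl2) would then give 15.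

Step 5. The most likely failure is oxidative homocoupling or oligomerisation of the electron-rich terminal alkyne 13 under CuI and amine before it is acylated, together with slow amine-induced decomposition of the bis-ynone product. The fallback is a copper-free carbonylative Sonogashira coupling, which assembles the ketone from three components. It sets out from 13 and returns at 15: 13 would be coupled with iodobenzene under CO (1 atm) with PdCl2(PPh3)2 and Et3N in THF, and no new isolated compound arises.

## Further compounds

F1 | step 2 | 1-(4-hydroxy-4-methyl-2-phenyl-4,5-dihydrofuran-3-yl)ethan-1-one (racemic) | CC(=O)C1=C(c2ccccc2)OCC1(C)O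
F2 | step 2 | 1-(4-methyl-2-phenylfuran-3-yl)ethan-1-one | CC(=O)c1c(-c2ccccc2)occ1C
F3 | step 2 | 1-(5-bromo-4-methyl-2-phenylfuran-3-yl)ethan-1-one | CC(=O)c1c(-c2ccccc2)oc(Br)c1C
F4 | step 3 | methyl 4-hydroxy-4-methyl-2-phenyl-5-[(triisopropylsilyl)ethynyl]-4,5-dihydrofuran-3-carboxylate (mixture of racemic diastereomers) | COC(=O)C1=C(c2ccccc2)OC(C#C[Si](C(C)C)(C(C)C)C(C)C)C1(C)O
F5 | step 3 | methyl 4-methyl-2-phenyl-5-[(triisopropylsilyl)ethynyl]furan-3-carboxylate | COC(=O)c1c(-c2ccccc2)oc(C#C[Si](C(C)C)(C(C)C)C(C)C)c1C
F6 | step 3 | {4-methyl-2-phenyl-5-[(triisopropylsilyl)ethynyl]furan-3-yl}methanol | OCc1c(-c2ccccc2)oc(C#C[Si](C(C)C)(C(C)C)C(C)C)c1C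
F7 | step 3 | 4-methyl-2-phenyl-5-[(triisopropylsilyl)ethynyl]furan-3-carbaldehyde | O=Cc1c(-c2ccccc2)oc(C#C[Si](C(C)C)(C(C)C)C(C)C)c1C
F8 | step 3 | 3-ethynyl-4-methyl-2-phenyl-5-[(triisopropylsilyl)ethynyl]furan | C#Cc1c(-c2ccccc2)oc(C#C[Si](C(C)C)(C(C)C)C(C)C)c1C
F9 | step 4 | 4-{4-methyl-2-phenyl-5-[(triisopropylsilyl)ethynyl]furan-3-yl}but-3-yn-2-ol (racemic) | CC(O)C#Cc1c(-c2ccccc2)oc(C#C[Si](C(C)C)(C(C)C)C(C)C)c1C
F10 | step 4 | 4-(5-ethynyl-4-methyl-2-phenylfuran-3-yl)but-3-yn-2-ol (racemic) | CC(O)C#Cc1c(-c2ccccc2)oc(C#C)c1C
F11 | step 4 | 4-[5-(3-hydroxy-3-phenylprop-1-yn-1-yl)-4-methyl-2-phenylfuran-3-yl]but-3-yn-2-ol (mixture of diastereomers) | CC(O)C#Cc1c(-c2ccccc2)oc(C#CC(O)c2ccccc2)c1C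
F0 | step 5 | none | none
A1 | alternative 1 | triisopropyl{[4-methyl-2-phenyl-5-(trimethylsilylethynyl)furan-3-yl]ethynyl}silane | Cc1c(C#C[Si](C)(C)C)oc(-c2ccccc2)c1C#C[Si](C(C)C)(C(C)C)C(C)C
A2 | alternative 1 | 3-methyl-1-phenyl-6-(trimethylsilyl)hexa-1,5-diyne-3,4-diol (mixture of diastereomers) | CC(O)(C#Cc1ccccc1)C(O)C#C[Si](C)(C)C
A3 | alternative 1 | 1-[(triisopropylsilyl)ethynyl]-1,2-benziodoxol-3(1H)-one | CC(C)[Si](C#CI1OC(=O)c2ccccc21)(C(C)C)C(C)C
A4 | alternative 2 | 3-methyl-5-phenyl-4-[(triisopropylsilyl)ethynyl]furan-2(5H)-one (racemic) | CC1=C(C#C[Si](C(C)C)(C(C)C)C(C)C)C(c2ccccc2)OC1=O
A5 | alternative 2 | 2-oxo-1-phenyl-4-(triisopropylsilyl)but-3-yn-1-yl 2-(diethoxyphosphoryl)propanoate (mixture of diastereomers) | CCOP(=O)(OCC)C(C)C(=O)OC(c1ccccc1)C(=O)C#C[Si](C(C)C)(C(C)C)C(C)C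
A6 | alternative 3 | tert-butyldimethylsilyl ether of 4-[4-methyl-2-phenyl-5-(triisopropylsilylethynyl)furan-3-yl]but-3-yn-2-ol (racemic) | CC(O[Si](C)(C)C(C)(C)C)C#Cc1c(-c2ccccc2)oc(C#C[Si](C(C)C)(C(C)C)C(C)C)c1C
A7 | alternative 3 | 5-[(tert-butyldimethylsilyl)oxy]-2-ethylidene-1-phenylhex-3-yn-1-one (racemic) | CC=C(C#CC(C)O[Si](C)(C)C(C)(C)C)C(=O)c1ccccc1
A8 | alternative 3 | 3-(triisopropylsilyl)prop-2-ynoyl chloride | O=C(Cl)C#C[Si](C(C)C)(C(C)C)C(C)C
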